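**Retrosynthetic overview**
1. Target 20 is a head-to-tail hexamer of 2,6-dihydroxy-1,4-phenylene oxide. It has no C–C bond outside its six benzene rings, so the five bonds to make are diaryl ether C–O bonds; the last step is a 14-fold O-demethylation of 19.
2. Each ether joins the hindered "head" oxygen of one ring (between two OMe) to the electron-rich "tail" carbon of the next. Both are nucleophiles by nature, so the tail carbon is used with reversed polarity, as an aryl(2,4,6-trimethoxyphenyl)iodonium salt (aryl cation equivalent) made in the flask from the aryl iodide.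
3. One bifunctional monomer, 4-iodo-2,6-dimethoxyphenol 2, is used four times: its phenol reacts now and its iodide is the latent electrophile of the next cycle, so no protecting-group step separates the cycles.
4. No ring is constructed; purchased benzene rings are joined in the order F, E, D, C, B, A.

Assumption: the target has no stereocentre and no configurationally stable axis, so it is achiral and "the single enantiomer" is the compound itself; no stereocontrol is needed.

**Route**

Step 1
Reactants: 1 2,6-dimethoxyphenol (syringol)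
Product: 2 4-iodo-2,6-dimethoxyphenol
Conditions: NIS (1.0 equiv), NaH (0.1 equiv), CHCl3, −45 °C to rt
Reagents that add atoms: N-iodosuccinimide O=C1CCC(=O)N1I
Why: Phenoxide-directed electrophilic aromatic iodination (SEAr): both ortho positions carry OMe, so the catalytic phenoxide takes iodine para to oxygen, by analogy with the NBS/NaH para-bromination of syringol, and the low temperature suppresses oxidative dimerisation; no stereocentre is formed.

Step 2
Reactants: 3 5-iodo-1,2,3-trimethoxybenzene; 2 4-iodo-2,6-dimethoxyphenol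
Product: 6 dimer iodide 5-(4-iodo-2,6-dimethoxyphenoxy)-1,2,3-trimethoxybenzene, via ring F aryliodine diacetate 4 (not isolated), via ring F iodonium tosylate 5 (not isolated)
Conditions: mCPBA (1.05 equiv), AcOH–CH2Cl2 1:4, rt; then 1,3,5-trimethoxybenzene (1.3 equiv), TsOH·H2O (1.05 equiv), 0 °C to rt; evaporate; then 2 (1.3 equiv), K2CO3 (4 equiv), MeCN, 55 °C
Reagents that add atoms: acetic acid CC(=O)O (acetate ligands of 4 only); 1,3,5-trimethoxybenzene COc1cc(OC)cc(OC)c1 (second aryl group of 5 only); p-toluenesulfonic acid monohydrate Cc1ccc(S(=O)(=O)O)cc1.O (counter-ion of 5 only); all three leave again before 6 is formed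
Why: Established sequence of peracid oxidation of an aryl iodide to its diacetate, TsOH-promoted SEAr ligand exchange with 1,3,5-trimethoxybenzene, and metal-free phenoxide O-arylation by ligand coupling at trivalent iodine; the phenoxide goes to the less electron-rich 3,4,5-trimethoxyphenyl group while the 2,4,6-trimethoxyphenyl group leaves as its iodide, the hindered phenoxide of 2 is a competent nucleophile, its C–I bond is inert without a transition metal, and no stereocentre is formed.

Step 3
Reactants: 6 dimer iodide; 2 4-iodo-2,6-dimethoxyphenol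
Product: 9 trimer iodide 5-[4-(4-iodo-2,6-dimethoxyphenoxy)-2,6-dimethoxyphenoxy]-1,2,3-trimethoxybenzene, via dimer aryliodine diacetate 7 (not isolated), via dimer iodonium tosylate 8 (not isolated)
Conditions: mCPBA (1.05 equiv), AcOH–CH2Cl2 1:4, 0 °C to rt; then 1,3,5-trimethoxybenzene (1.5 equiv), TsOH·H2O (1.05 equiv), 0 °C; evaporate; then 2 (1.3 equiv), K2CO3 (4 equiv), MeCN, 55 °C
Reagents that add atoms: acetic acid CC(=O)O (acetate ligands of 7 only); 1,3,5-trimethoxybenzene COc1cc(OC)cc(OC)c1 (second aryl group of 8 only); p-toluenesulfonic acid monohydrate Cc1ccc(S(=O)(=O)O)cc1.O (counter-ion of 8 only); all three leave again before 9 is formed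
Why: Proposed new method: the step 2 cycle applied to an iodide that already carries a phloroglucinol-type ring; iodine is the most easily oxidised atom of 6, the neutral diacetate 7 does not attack arenes without strong acid, iodine sits para to the ether oxygen so no cyclic iodonium can form, and TsOH is added only when the more nucleophilic, unhindered 1,3,5-trimethoxybenzene is present in excess, so the cationic trivalent iodine is trapped as 8 instead of arylating a second molecule of 6, after which ligand coupling transfers the ring bearing para-aryloxy and meta-methoxy groups to phenoxide 2; the closest known reactions are the one-pot synthesis of aryl(2,4,6-trimethoxyphenyl)iodonium tosylates from aryl iodides and the diaryliodonium O-arylation of 2,6-disubstituted phenols; no stereocentre is formed.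

Step 4
Reactants: 9 trimer iodide; 2 4-iodo-2,6-dimethoxyphenol
Product: 12 tetramer iodide 5-{4-[4-(4-iodo-2,6-dimethoxyphenoxy)-2,6-dimethoxyphenoxy]-2,6-dimethoxyphenoxy}-1,2,3-trimethoxybenzene, via trimer aryliodine diacetate 10 (not isolated), via trimer iodonium tosylate 11 (not isolated)
Conditions: mCPBA (1.05 equiv), AcOH–CH2Cl2 1:4, 0 °C to rt; then 1,3,5-trimethoxybenzene (1.5 equiv), TsOH·H2O (1.05 equiv), 0 °C; evaporate; then 2 (1.3 equiv), K2CO3 (4 equiv), MeCN, 55 °C
Reagents that add atoms: acetic acid CC(=O)O (acetate ligands of 10 only); 1,3,5-trimethoxybenzene COc1cc(OC)cc(OC)c1 (second aryl group of 11 only); p-toluenesulfonic acid monohydrate Cc1ccc(S(=O)(=O)O)cc1.O (counter-ion of 11 only); all three leave again before 12 is formed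
Why: Proposed new method: the step 3 cycle on the trimer, resting on the same reasoning (oxidation at iodine first, acid-gated SEAr ligand exchange in the presence of excess 1,3,5-trimethoxybenzene, then ligand coupling at trivalent iodine that keeps the most electron-rich aryl group on iodine); the closest known reactions are the one-pot aryl(2,4,6-trimethoxyphenyl)iodonium tosylate synthesis and the diaryliodonium O-arylation of hindered phenols; no stereocentre is formed.

Step 5
Reactants: 12 tetramer iodide; 2 4-iodo-2,6-dimethoxyphenol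
Product: 15 pentamer iodide 5-(4-{4-[4-(4-iodo-2,6-dimethoxyphenoxy)-2,6-dimethoxyphenoxy]-2,6-dimethoxyphenoxy}-2,6-dimethoxyphenoxy)-1,2,3-trimethoxybenzene, via tetramer aryliodine diacetate 13 (not isolated), via tetramer iodonium tosylate 14 (not isolated)
Conditions: mCPBA (1.05 equiv), AcOH–CH2Cl2 1:4, 0 °C to rt; then 1,3,5-trimethoxybenzene (2 equiv), TsOH·H2O (1.05 equiv), 0 °C; evaporate; then 2 (1.3 equiv), K2CO3 (4 equiv), MeCN, 55 °C
Reagents that add atoms: acetic acid CC(=O)O (acetate ligands of 13 only); 1,3,5-trimethoxybenzene COc1cc(OC)cc(OC)c1 (second aryl group of 14 only); p-toluenesulfonic acid monohydrate Cc1ccc(S(=O)(=O)O)cc1.O (counter-ion of 14 only); all three leave again before 15 is formed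
Why: Proposed new method: the step 3 cycle on the tetramer, where three inner rings now compete with 1,3,5-trimethoxybenzene for the cationic trivalent iodine, so the trap is raised to 2 equiv and the acid is added cold; the mechanism (oxidation at iodine, SEAr ligand exchange, ligand coupling) and the closest known reactions (one-pot aryl(2,4,6-trimethoxyphenyl)iodonium tosylate synthesis, diaryliodonium O-arylation of hindered phenols) are unchanged; no stereocentre is formed.

Step 6
Reactants: 15 pentamer iodide; 16 2,4,6-trimethoxyphenol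
Product: 19 hexamer tetradecamethyl ether 5-[4-(4-{4-[4-(2,4,6-trimethoxyphenoxy)-2,6-dimethoxyphenoxy]-2,6-dimethoxyphenoxy}-2,6-dimethoxyphenoxy)-2,6-dimethoxyphenoxy]-1,2,3-trimethoxybenzene, via pentamer aryliodine diacetate 17 (not isolated), via pentamer iodonium tosylate 18 (not isolated)
Conditions: mCPBA (1.05 equiv), AcOH–CH2Cl2 1:4, 0 °C to rt; then 1,3,5-trimethoxybenzene (2 equiv), TsOH·H2O (1.05 equiv), 0 °C; evaporate; then 16 (1.5 equiv), K2CO3 (4 equiv), MeCN, 55 °C, argon
Reagents that add atoms: acetic acid CC(=O)O (acetate ligands of 17 only); 1,3,5-trimethoxybenzene COc1cc(OC)cc(OC)c1 (second aryl group of 18 only); p-toluenesulfonic acid monohydrate Cc1ccc(S(=O)(=O)O)cc1.O (counter-ion of 18 only); all three leave again before 19 is formed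
Why: Proposed new method: the step 3 cycle on the pentamer, closed with the halogen-free ring A phenoxide, whose oxygen between two OMe groups attacks trivalent iodine and is transferred to the pentamer aryl group by ligand coupling while 2-iodo-1,3,5-trimethoxybenzene leaves; the closest known reactions are the one-pot aryl(2,4,6-trimethoxyphenyl)iodonium tosylate synthesis and the diaryliodonium O-arylation of hindered phenols; no stereocentre is formed.

Step 7
Reactants: 19 hexamer tetradecamethyl ether
Product: 20 CNP0187343.0 (target)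
Conditions: BBr3 (45 equiv), CH2Cl2, −78 °C to rt, 24 h, argon; degassed H2O quench; Sephadex LH-20 (degassed MeOH)
Reagents that add atoms: none
Why: Lewis-acid aryl methyl ether cleavage (BBr3 demethylation): bromide attacks the methyl group of each O–B adduct by SN2, whereas the five diaryl ether oxygens have no sp3 carbon and survive, and the air-sensitive polyphenol is kept under argon; no stereocentre is formed.

**Compound list**
1 | 2,6-dimethoxyphenol (syringol) | COc1cccc(OC)c1O | starting material
2 | 4-iodo-2,6-dimethoxyphenol (OH between the two OMe groups, I para to OH) | COc1cc(I)cc(OC)c1O | intermediate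
3 | 5-iodo-1,2,3-trimethoxybenzene (ring F) | COc1cc(I)cc(OC)c1OC | starting material
4 | ring F aryliodine diacetate, 5-(diacetoxyiodo)-1,2,3-trimethoxybenzene | COc1cc(I(OC(C)=O)OC(C)=O)cc(OC)c1OC | intermediate
5 | ring F iodonium tosylate, (3,4,5-trimethoxyphenyl)(2,4,6-trimethoxyphenyl)iodonium p-toluenesulfonate | COc1cc([I+]c2c(OC)cc(OC)cc2OC)cc(OC)c1OC.Cc1ccc(S(=O)(=O)[O-])cc1 | intermediate
6 | dimer iodide, 5-(4-iodo-2,6-dimethoxyphenoxy)-1,2,3-trimethoxybenzene | COc1cc(Oc2c(OC)cc(I)cc2OC)cc(OC)c1OC | intermediate
7 | dimer aryliodine diacetate (6 with I replaced by I(OAc)2) | COc1cc(Oc2c(OC)cc(I(OC(C)=O)OC(C)=O)cc2OC)cc(OC)c1OC | intermediate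
8 | dimer iodonium tosylate, [3,5-dimethoxy-4-(3,4,5-trimethoxyphenoxy)phenyl](2,4,6-trimethoxyphenyl)iodonium p-toluenesulfonate | COc1cc(Oc2c(OC)cc([I+]c3c(OC)cc(OC)cc3OC)cc2OC)cc(OC)c1OC.Cc1ccc(S(=O)(=O)[O-])cc1 | intermediate
9 | trimer iodide, 5-[4-(4-iodo-2,6-dimethoxyphenoxy)-2,6-dimethoxyphenoxy]-1,2,3-trimethoxybenzene | COc1cc(Oc2c(OC)cc(Oc3c(OC)cc(I)cc3OC)cc2OC)cc(OC)c1OC | intermediate
10 | trimer aryliodine diacetate (9 with I replaced by I(OAc)2) | COc1cc(Oc2c(OC)cc(Oc3c(OC)cc(I(OC(C)=O)OC(C)=O)cc3OC)cc2OC)cc(OC)c1OC | intermediate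
11 | trimer iodonium tosylate (9 with I replaced by the (2,4,6-trimethoxyphenyl)iodonium group, tosylate counter-ion) | COc1cc(Oc2c(OC)cc(Oc3c(OC)cc([I+]c4c(OC)cc(OC)cc4OC)cc3OC)cc2OC)cc(OC)c1OC.Cc1ccc(S(=O)(=O)[O-])cc1 | intermediate
12 | tetramer iodide, 5-{4-[4-(4-iodo-2,6-dimethoxyphenoxy)-2,6-dimethoxyphenoxy]-2,6-dimethoxyphenoxy}-1,2,3-trimethoxybenzene | COc1cc(Oc2c(OC)cc(Oc3c(OC)cc(Oc4c(OC)cc(I)cc4OC)cc3OC)cc2OC)cc(OC)c1OC | intermediate
13 | tetramer aryliodine diacetate (12 with I replaced by I(OAc)2) | COc1cc(Oc2c(OC)cc(Oc3c(OC)cc(Oc4c(OC)cc(I(OC(C)=O)OC(C)=O)cc4OC)cc3OC)cc2OC)cc(OC)c1OC | intermediate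
14 | tetramer iodonium tosylate (12 with I replaced by the (2,4,6-trimethoxyphenyl)iodonium group, tosylate counter-ion) | COc1cc(Oc2c(OC)cc(Oc3c(OC)cc(Oc4c(OC)cc([I+]c5c(OC)cc(OC)cc5OC)cc4OC)cc3OC)cc2OC)cc(OC)c1OC.Cc1ccc(S(=O)(=O)[O-])cc1 | intermediate
15 | pentamer iodide, 5-(4-{4-[4-(4-iodo-2,6-dimethoxyphenoxy)-2,6-dimethoxyphenoxy]-2,6-dimethoxyphenoxy}-2,6-dimethoxyphenoxy)-1,2,3-trimethoxybenzene | COc1cc(Oc2c(OC)cc(Oc3c(OC)cc(Oc4c(OC)cc(Oc5c(OC)cc(I)cc5OC)cc4OC)cc3OC)cc2OC)cc(OC)c1OC | intermediate
16 | 2,4,6-trimethoxyphenol (ring A) | COc1cc(OC)c(O)c(OC)c1 | starting material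
17 | pentamer aryliodine diacetate (15 with I replaced by I(OAc)2) | COc1cc(Oc2c(OC)cc(Oc3c(OC)cc(Oc4c(OC)cc(Oc5c(OC)cc(I(OC(C)=O)OC(C)=O)cc5OC)cc4OC)cc3OC)cc2OC)cc(OC)c1OC | intermediate
18 | pentamer iodonium tosylate (15 with I replaced by the (2,4,6-trimethoxyphenyl)iodonium group, tosylate counter-ion) | COc1cc(Oc2c(OC)cc(Oc3c(OC)cc(Oc4c(OC)cc(Oc5c(OC)cc([I+]c6c(OC)cc(OC)cc6OC)cc5OC)cc4OC)cc3OC)cc2OC)cc(OC)c1OC.Cc1ccc(S(=O)(=O)[O-])cc1 | intermediate
19 | hexamer tetradecamethyl ether, 5-[4-(4-{4-[4-(2,4,6-trimethoxyphenoxy)-2,6-dimethoxyphenoxy]-2,6-dimethoxyphenoxy}-2,6-dimethoxyphenoxy)-2,6-dimethoxyphenoxy]-1,2,3-trimethoxybenzene | COc1cc(Oc2c(OC)cc(Oc3c(OC)cc(Oc4c(OC)cc(Oc5c(OC)cc(Oc6c(OC)cc(OC)cc6OC)cc5OC)cc4OC)cc3OC)cc2OC)cc(OC)c1OC | intermediate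
20 | CNP0187343.0, 2-[4-(4-{4-[4-(3,4,5-trihydroxyphenoxy)-3,5-dihydroxyphenoxy]-3,5-dihydroxyphenoxy}-3,5-dihydroxyphenoxy)-3,5-dihydroxyphenoxy]benzene-1,3,5-triol (achiral) | Oc1cc(O)c(Oc2cc(O)c(Oc3cc(O)c(Oc4cc(O)c(Oc5cc(O)c(Oc6cc(O)c(O)c(O)c6)c(O)c5)c(O)c4)c(O)c3)c(O)c2)c(O)c1 | target

**Totals**
Total step count: 7. Longest linear sequence: 7 steps (1 → 2 → 6 → 9 → 12 → 15 → 19 → 20).

**Three steps most likely to fail, with fallbacks**

Step 5 is the most exposed monomer-adding cycle. Trivalent iodine must be generated on a tetramer whose three inner rings are phloroglucinol-like, so ring oxidation by the peracid or intermolecular self-arylation may outrun capture by 1,3,5-trimethoxybenzene. The fallback sets out from 12 and comes back at 15. Iodine–magnesium exchange on 12 (iPrMgCl·LiCl, THF, −15 °C), then B(OMe)3 and aqueous NH4Cl, gives the tetramer boronic acid F1. Chan–Lam–Evans coupling of F1 with phenol 2 (Cu(OAc)2, pyridine, 4 Å molecular sieves, air, CH2Cl2, rt) gives 15. The oligomer now reacts as the carbon nucleophile and divalent copper is the oxidant, so neither peracid nor cationic trivalent iodine meets the electron-rich rings. Aryl iodides are inert under these conditions, so the iodide of 2 is carried into 15.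

Step 6 has the same hazard on the largest iodide, and its nucleophile 16 is very easily oxidised. The fallback sets out from 15 and comes back at 19. It is a direct CuI-catalysed Ullmann etherification of 15 with 16 (CuI, picolinic acid, K3PO4, DMSO, 90 °C), using the iodide with its normal polarity. Because 16 carries no halogen, the self-coupling that rules this out for monomer 2 cannot occur. No new compound is made (F0).

Step 7 requires fourteen demethylations on one molecule, and the free polyphenol autoxidises readily, so incomplete cleavage and loss on isolation are both likely. The fallback sets out from 19 and comes back at 20. After the same BBr3 treatment the crude polyphenol is not purified but acetylated at once (Ac2O, pyridine, DMAP, rt) to the stable tetradecaacetate F2. F2 is chromatographed on silica to remove under-demethylated material. It is then deacetylated by acid methanolysis (HCl generated from AcCl in degassed MeOH, 40 °C, argon), which avoids the phenolate autoxidation that a basic deacetylation would invite, and evaporation gives 20.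

**Further compounds**
F1 | step 5 | tetramer boronic acid (12 with I replaced by B(OH)2) | COc1cc(Oc2c(OC)cc(Oc3c(OC)cc(Oc4c(OC)cc(B(O)O)cc4OC)cc3OC)cc2OC)cc(OC)c1OC
F0 | step 6 | none | none
F2 | step 7 | tetradecaacetate of 20 (every OH of 20 as OAc) | CC(=O)Oc1cc(OC(C)=O)c(Oc2cc(OC(C)=O)c(Oc3cc(OC(C)=O)c(Oc4cc(OC(C)=O)c(Oc5cc(OC(C)=O)c(Oc6cc(OC(C)=O)c(OC(C)=O)c(OC(C)=O)c6)c(OC(C)=O)c5)c(OC(C)=O)c4)c(OC(C)=O)c3)c(OC(C)=O)c2)c(OC(C)=O)c1
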